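**Plan**

- Numbering used below: C1 = oxirane carbon bearing CH2OBz, C2 (OH), C3 (OBz), C4=C5, C6 = oxirane CH. The enabling feature is the C1–O–C6 oxirane fused to a six-membered carbocycle whose other four carbons (C2–C5) can be raised to the diene level. Such a benzene oxide is the 6π valence tautomer of a seven-membered oxepin (O plus C1–C6).
- Retrosynthesis cuts, in order: the C3 ester O–acyl bond; the C3–O bond (water opening of a C2/C3 oxirane); the C3–O bond of that oxirane with return of oxygen to C5 (a C2,C5-endoperoxide); then the two peroxide C–O bonds and the C1–C6 σ bond, which leads to (oxepin-2-yl)methyl benzoate.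
- Forward: a Diels–Alder reaction gives a cyclohexa-1,4-diene; epoxidation, benzoylation, bromination and double dehydrobromination give the oxepin. The key step recloses the seven-membered ring to the six-membered carbocycle and traps it with singlet oxygen. Phosphite rearrangement, hydrolysis and enzymatic benzoylation finish the route.
- Stereochemistry: C1/C6 are cis from the disrotatory closure, C2 comes from attack of singlet oxygen anti to the oxirane, C3 from SN2 inversion. The absolute configuration is selected in the last step by a lipase, because an arene oxide of this type racemises through its achiral oxepin.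

Key step: step 7

Remark on the chemistry: an oxepin and its arene oxide valence tautomer interconvert rapidly at room temperature, so the material obtained in step 6 is treated as one substance and entered under its expected main tautomer 9; the arene oxide tautomer is entered as 10 at step 7, where it is the reacting species. Since the oxepin stage erases chirality, 5–8 and 11–14 are racemates, and their SMILES (and that of the rapidly racemising 10) show the enantiomer that is carried into 15.

**Route**

Step 1
Reactants: 1 buta-1,3-diene; 2 methyl propiolate
Product: 3 methyl cyclohexa-1,4-diene-1-carboxylate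
Conditions: 1 (3 equiv), toluene, hydroquinone (cat.), sealed tube, 110 °C
Reagents that add atoms: none
Why: a thermal Diels–Alder reaction of an electron-poor alkyne with a symmetric diene should give the skipped 1,4-diene with the ester on an sp2 carbon, with no regio- or stereochemical issue.

Step 2
Reactants: 3 methyl cyclohexa-1,4-diene-1-carboxylate
Product: 4 (cyclohexa-1,4-dien-1-yl)methanol
Conditions: i-Bu2AlH (2.2 equiv), CH2Cl2, −78 to 0 °C; aq. potassium sodium tartrate
Reagents that add atoms: none
Why: 1,2-reduction of a conjugated ester with i-Bu2AlH should give the allylic alcohol without touching either alkene.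

Step 3
Reactants: 4 (cyclohexa-1,4-dien-1-yl)methanol
Product: 5 rac-(7-oxabicyclo[4.1.0]hept-3-en-1-yl)methanol
Conditions: VO(acac)2 (2 mol %), t-BuOOH (1.2 equiv), CH2Cl2, 0 °C to rt
Reagents that add atoms: tert-butyl hydroperoxide, CC(C)(C)OO
Why: hydroxyl-directed vanadium-catalysed epoxidation should deliver oxygen only to the allylic trisubstituted alkene and leave the remote disubstituted alkene; the cis-fused oxirane carbons (future C1 and C6) form as a racemate, which does not matter because this configuration is erased in step 6.

Step 4
Reactants: 5 rac-(7-oxabicyclo[4.1.0]hept-3-en-1-yl)methanol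
Product: 6 rac-(7-oxabicyclo[4.1.0]hept-3-en-1-yl)methyl benzoate
Conditions: BzCl (1.2 equiv), Et3N, 4-(dimethylamino)pyridine (cat.), CH2Cl2, 0 °C
Reagents that add atoms: benzoyl chloride, O=C(Cl)c1ccccc1
Why: routine acylation of the primary alcohol installs the CH2OBz group of the target and removes a free hydroxyl before the bromination, base and oxidation steps.

Step 5
Reactants: 6 rac-(7-oxabicyclo[4.1.0]hept-3-en-1-yl)methyl benzoate
Product: 7 rac-(trans-3,4-dibromo-7-oxabicyclo[4.1.0]heptan-1-yl)methyl benzoate
Conditions: Br2 (1.0 equiv), CH2Cl2, −78 °C
Reagents that add atoms: bromine, BrBr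
Why: anti addition of bromine through a bromonium ion should give the trans-dibromide, and either diastereomer with respect to the oxirane converges on the same diene in step 6.

Step 6
Reactants: 7 rac-(trans-3,4-dibromo-7-oxabicyclo[4.1.0]heptan-1-yl)methyl benzoate
Product: 9 (oxepin-2-yl)methyl benzoate, via allylic bromide 8 (not isolated)
Conditions: DBU (3 equiv), THF, 0 °C to rt, base-washed glassware, dark
Reagents that add atoms: none
Why: two successive anti E2 dehydrobrominations, each taking a proton from a CH2 group next to an oxirane carbon (the first gives allylic bromide 8 or its regioisomer, which converge), should give the cyclohexa-2,4-diene oxide, whose thermally allowed disrotatory 6π ring opening (oxepin–benzene oxide valence tautomerism) breaks the C1–C6 bond and, for a 2-substituted system, is expected to leave the material mainly as the oxepin 9, with loss of both stereocentres.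

Step 7
Reactants: 9 (oxepin-2-yl)methyl benzoate
Product: 11 rac-(3,6,7-trioxatricyclo[3.2.2.0^2,4]non-8-en-2-yl)methyl benzoate (peroxide bridge anti to the oxirane oxygen), via arene oxide 10 (not isolated)
Conditions: O2, hν (visible), 5,10,15,20-tetraphenylporphyrin (cat.), CH2Cl2, −30 °C
Reagents that add atoms: dioxygen, O=O
Why: The seven-membered oxepin 9 should undergo thermal disrotatory 6π electrocyclisation, forming the C1–C6 σ bond and so contracting the oxacycle to the six-membered carbocycle (with its fused oxirane) of arene oxide 10, which is drained from the fast equilibrium by suprafacial [4+2] cycloaddition of singlet oxygen across C2 and C5 of its s-cis diene. The closest known reaction type is the Diels–Alder trapping of the benzene oxide tautomer of oxepin–benzene oxide pairs by singlet oxygen and other dienophiles. The carbocycle (and with it the oxirane) closes by 6π electrocyclisation, and the 1,2-dioxane ring closes by concerted [4+2] cycloaddition. C1 and C6 are cis through the geometry of the disrotatory closure (both enantiomers form, since 9 is achiral), and C2 and C5 are set relative to them by approach of singlet oxygen to the diene face anti to the oxirane oxygen, that is syn to CH2OBz. The step needs chemoselectivity for the diene of the minor tautomer 10 over ene or [2+2] oxidation of the enol-ether bonds of 9; this should be secured by tautomerisation being much faster than oxygenation and by the high reactivity of singlet oxygen towards a planar cyclohexa-1,3-diene, while the low temperature keeps the endoperoxide from rearranging and the arene oxide from aromatising.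

Step 8
Reactants: 11 rac-(3,6,7-trioxatricyclo[3.2.2.0^2,4]non-8-en-2-yl)methyl benzoate
Product: 13 rac-(3,8-dioxatricyclo[5.1.0.0^2,4]oct-5-en-1-yl)methyl benzoate (anti-dioxide), via phosphonium alkoxide 12 (not isolated)
Conditions: P(OMe)3 (1.1 equiv), CH2Cl2, −20 °C to rt
Reagents that add atoms: none
Why: deoxygenation of an unsaturated bicyclic endoperoxide by a trivalent phosphorus reagent to a vinyl oxirane: the phosphite should attack the less hindered peroxide oxygen (on C5, away from quaternary C1), and the C2 alkoxide of 12 then closes onto C3 in a syn SN2′ displacement that expels trimethyl phosphate from C5 and moves the alkene to C4=C5, so that C2 keeps its configuration, C3 receives oxygen on the same face and the new oxirane is anti to the first.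

Step 9
Reactants: 13 rac-(3,8-dioxatricyclo[5.1.0.0^2,4]oct-5-en-1-yl)methyl benzoate
Product: 14 rac-[(1R*,2S*,3R*,6S*)-2,3-dihydroxy-7-oxabicyclo[4.1.0]hept-4-en-1-yl]methyl benzoate
Conditions: H2O–THF (1:2), HClO4 (cat.), 0 °C; NaHCO3 quench
Reagents that add atoms: water, O
Why: acid-catalysed hydrolysis of a vinyl oxirane: water should attack the allylic carbon C3 of the more basic 2,3-oxirane from the face opposite to the leaving oxygen (inversion at C3, retention at C2) to give the trans-2,3-diol, while the 1,6-oxirane is less basic (CH2OBz on C1) and its allylic carbon C6 is shielded on the attack face by the adjacent CH2OBz.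

Step 10
Reactants: 14 rac-[(1R*,2S*,3R*,6S*)-2,3-dihydroxy-7-oxabicyclo[4.1.0]hept-4-en-1-yl]methyl benzoate
Product: 15 [(1R,2S,3R,6S)-3-(benzoyloxy)-2-hydroxy-7-oxabicyclo[4.1.0]hept-4-en-1-yl]methyl benzoate
Conditions: vinyl benzoate (3 equiv), Burkholderia cepacia lipase (immobilised), t-BuOMe, 35 °C, stopped short of half conversion
Reagents that add atoms: vinyl benzoate, C=COC(=O)c1ccccc1
Why: lipase-catalysed transesterification used as a kinetic resolution of a secondary allylic alcohol: only the unhindered allylic C3 hydroxyl should reach the acyl-enzyme (C2–OH is flanked by quaternary C1), and by the empirical size rule for lipase acylation of secondary alcohols the (3R)-carbinol (large C2 flank, medium vinyl flank) should react first, so the benzoate and the absolute configuration are installed together while the (3S)-diol stays unreacted and is removed by chromatography; no new stereocentre is formed.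

**Compound list**

1 | buta-1,3-diene | C=CC=C | starting material
2 | methyl propiolate (methyl prop-2-ynoate) | C#CC(=O)OC | starting material
3 | methyl cyclohexa-1,4-diene-1-carboxylate | COC(=O)C1=CCC=CC1 | intermediate
4 | (cyclohexa-1,4-dien-1-yl)methanol | OCC1=CCC=CC1 | intermediate
5 | rac-(7-oxabicyclo[4.1.0]hept-3-en-1-yl)methanol | OC[C@]12O[C@H]1CC=CC2 | intermediate
6 | rac-(7-oxabicyclo[4.1.0]hept-3-en-1-yl)methyl benzoate | O=C(OC[C@]12O[C@H]1CC=CC2)c1ccccc1 | intermediate
7 | rac-(trans-3,4-dibromo-7-oxabicyclo[4.1.0]heptan-1-yl)methyl benzoate | O=C(OC[C@]12O[C@H]1C[C@H](Br)[C@@H](Br)C2)c1ccccc1 | intermediate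
8 | rac-(3-bromo-7-oxabicyclo[4.1.0]hept-4-en-1-yl)methyl benzoate (allylic bromide from the first elimination; the 4-bromo-hept-2-ene regioisomer converges) | O=C(OC[C@]12O[C@H]1C=C[C@@H](Br)C2)c1ccccc1 | intermediate
9 | (oxepin-2-yl)methyl benzoate | O=C(OCC1=CC=CC=CO1)c1ccccc1 | intermediate
10 | (7-oxabicyclo[4.1.0]hepta-2,4-dien-1-yl)methyl benzoate (arene oxide, minor valence tautomer of 9, racemises through 9) | O=C(OC[C@]12O[C@H]1C=CC=C2)c1ccccc1 | intermediate
11 | rac-(3,6,7-trioxatricyclo[3.2.2.0^2,4]non-8-en-2-yl)methyl benzoate (peroxide bridge anti to the oxirane oxygen) | O=C(OC[C@]12O[C@H]1[C@H]3C=C[C@@H]2OO3)c1ccccc1 | intermediate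
12 | zwitterion from 11 and trimethyl phosphite: C5–O–P(OMe)3 phosphonium, C2 alkoxide | O=C(OC[C@]12O[C@H]1[C@H](O[P+](OC)(OC)OC)C=C[C@@H]2[O-])c1ccccc1 | intermediate
13 | rac-(3,8-dioxatricyclo[5.1.0.0^2,4]oct-5-en-1-yl)methyl benzoate (the two oxirane oxygens on opposite faces) | O=C(OC[C@]12O[C@H]1C=C[C@@H]3O[C@H]23)c1ccccc1 | intermediate
14 | rac-[(1R*,2S*,3R*,6S*)-2,3-dihydroxy-7-oxabicyclo[4.1.0]hept-4-en-1-yl]methyl benzoate | O=C(OC[C@]12O[C@H]1C=C[C@@H](O)[C@@H]2O)c1ccccc1 | intermediate
15 | [(1R,2S,3R,6S)-3-(benzoyloxy)-2-hydroxy-7-oxabicyclo[4.1.0]hept-4-en-1-yl]methyl benzoate | O=C(OC[C@]12O[C@H]1C=C[C@@H](OC(=O)c1ccccc1)[C@@H]2O)c1ccccc1 | target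

**Step count**

Total steps: 10. Longest linear sequence: 10 steps (from 1 and 2 to 15).

**Steps most likely to fail**

Step 8. The phosphite may attack the peroxide oxygen on C2 instead, or the phosphorane may form reversibly and close from the C5 alkoxide; either would place the new oxirane at C4/C5 and the alkene at C2=C3. The fallback sets out from 11 and returns at 13. The peroxide bond is reduced with thiourea in MeOH at 0 °C to the cis-ene-diol rac-[2,5-dihydroxy-7-oxabicyclo[4.1.0]hept-3-en-1-yl]methyl benzoate F1. The less hindered C5 hydroxyl is sulfonylated (MsCl, Et3N, CH2Cl2, −40 °C) to rac-[2-hydroxy-5-(methanesulfonyloxy)-7-oxabicyclo[4.1.0]hept-3-en-1-yl]methyl benzoate F2. DBU is then added, so that the C2 alkoxide closes onto C3 with syn SN2′ loss of methanesulfonate to give 13. The two oxygens are thus told apart in a separate sulfonylation under steric control and not in the peroxide cleavage.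

Step 9. Ionisation to an allyl cation would erode the trans selectivity and allow conjugate attack of water at C5; the 1,6-oxirane may also open, or the primary benzoate may migrate under acid. The fallback sets out from 13 and returns at 14. 13 is opened with AcOH/NaOAc at rt (buffered SN2 acidolysis at C3 by a carboxylate/carboxylic acid pair) to rac-[3-acetoxy-2-hydroxy-7-oxabicyclo[4.1.0]hept-4-en-1-yl]methyl benzoate F3. The acetate is then removed with Candida antarctica lipase B and n-BuOH in t-BuOMe, which cleaves acetates far faster than benzoates. By the same enantiomer preference as in step 10 the (3R)-ester should be deacylated first, so 14 re-enters the route already enriched in the wanted enantiomer and step 10 completes the resolution.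

Step 10. The lipase may discriminate poorly between the enantiomers of 14, or benzoyl transfer from the acyl-enzyme may be sluggish. The fallback sets out from 14 and returns at 15. A non-enzymatic acylative kinetic resolution is run with the chiral isothiourea homobenzotetramisole (2-phenyl-3,4-dihydro-2H-pyrimido[2,1-b][1,3]benzothiazole; the enantiomer that acylates the (3S)-alcohol, fixed by a test on the racemate), (i-PrCO)2O and i-Pr2NEt in CHCl3 at 0 °C. This catalyst class recognises the π-system next to an allylic carbinol and should convert the unwanted enantiomer into [(1S,2R,3S,6R)-2-hydroxy-3-(2-methylpropanoyloxy)-7-oxabicyclo[4.1.0]hept-4-en-1-yl]methyl benzoate F4. The recovered (1R,2S,3R,6S)-14 is then benzoylated at the unhindered C3 hydroxyl (BzCl, pyridine, CH2Cl2, −20 °C) to give 15.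

**Further compounds**

F1 | step 8 | rac-[2,5-dihydroxy-7-oxabicyclo[4.1.0]hept-3-en-1-yl]methyl benzoate (hydroxyls cis to each other, anti to the oxirane oxygen) | O=C(OC[C@]12O[C@H]1[C@H](O)C=C[C@@H]2O)c1ccccc1
F2 | step 8 | rac-[2-hydroxy-5-(methanesulfonyloxy)-7-oxabicyclo[4.1.0]hept-3-en-1-yl]methyl benzoate | O=C(OC[C@]12O[C@H]1[C@H](OS(C)(=O)=O)C=C[C@@H]2O)c1ccccc1
F3 | step 9 | rac-[3-acetoxy-2-hydroxy-7-oxabicyclo[4.1.0]hept-4-en-1-yl]methyl benzoate (relative configuration as in 15) | O=C(OC[C@]12O[C@H]1C=C[C@@H](OC(C)=O)[C@@H]2O)c1ccccc1
F4 | step 10 | [(1S,2R,3S,6R)-2-hydroxy-3-(2-methylpropanoyloxy)-7-oxabicyclo[4.1.0]hept-4-en-1-yl]methyl benzoate | O=C(OC[C@@]12O[C@@H]1C=C[C@H](OC(=O)C(C)C)[C@H]2O)c1ccccc1
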